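Ring atoms carry isochromene locants throughout (C1, O2, C3, C4, C4a, C5–C8, C8a). Side-chain atoms are counted from the carboxyl carbon ("chain C3" is the methyl-bearing stereocentre, chain C7 is bonded to ring C3).

## Analysis of the target

Target 24 is a 7,8-dihydro-6H-isochromen-6-one: a 4-ylidene-4H-pyran (O2, C1, C3, C4, C4a, C8a) fused along C4a–C8a to a six-membered carbocycle (C4a, C5, C6, C7, C8, C8a). It carries chlorine on C5 and a (4E,6E)-3,5-dimethylhepta-4,6-dienoic acid chain on C3. There are three stereocentres. C7 (S) is a methyl-bearing tertiary alcohol and C8 (R) a secondary alcohol, trans to each other on the ring. Chain C3 (S) lies six bonds from the ring and cannot influence, or be influenced by, the ring centres, so it is best bought from the chiral pool. The C8 carbinol is allylic to the enol ether C1=C8a and ionises in acid to a benzopyrylium-type cation. C1–H is the exposed electrophilic position of the pyran. The C6/C7 ketol can suffer base-induced acyloin shift, and the chloro-enone and the diene rule out strong reductants. The difficulty is twofold: C7 is a fully substituted carbinol between two oxidised carbons and must be made as one enantiomer with no neighbouring stereocentre to lean on, and the push–pull pyranylidene has to be joined to its arm at C4a although C1 is the more accessible carbon. The strategy rests on one feature: C7 bears a hydroxyl and lies between the C6 ketone and the oxygenated C8, so C7–C8 is an acyloin bond. It can be made from a C8 aldehyde on C8a and a C7 methyl ketone by polarity reversal of the aldehyde, and the C8 alcohol then follows by reduction directed by the new C7 hydroxyl.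

## Retrosynthetic reasoning

**24 to 22.** The acid of 24 is kept to the end as the silylethyl ester 23, because that ester falls under near-neutral conditions that spare the ionisable C8 carbinol and the ketol. The C8–H bond of 23 is cut next, giving the 6,8-dione 22. The C7 hydroxyl of 22 can carry the hydride to the same face of C8, which gives the trans diol, so only C7 needs external control.

**22 to 21.** The C7–C8 bond is cut, which opens the carbocycle to the monocyclic pyran 21 with a formyl group on C8a and a chloro-1,2-diketone arm on C4a. This is the only cut that removes the quaternary stereocentre and a ring together and leaves two ordinary carbonyl groups. The forward reaction must turn the aldehyde carbon into a nucleophile, close a six-membered ring onto the methyl ketone and choose one face of that ketone.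

**21 to 19.** Aldehyde and 1,2-diketone are not carried together for longer than necessary. The C7 ketone of 21 is masked as the dimethyl ketal 20, and the formyl carbon of 20 is traced to a carbonylative reduction of the C8a triflate 19. The aldehyde therefore appears after all base- and nucleophile-mediated steps, and the hydride source of the formylation never meets a free 1,2-diketone.

**19 to 11 and 18.** The chain C6=C7 double bond is cut by a phosphonate olefination between the pyranylmethyl phosphonate 11 and the enal 18. This is the convergent joint. The chiral fragment enters late, and the disubstituted E alkene is the normal outcome of a stabilised phosphonate.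

**11 to 5 and 8.** The C5–Cl bond is removed first (11 to 10), since C5 of 10 is the terminus of the donor system of the ring oxygen and the natural site of electrophilic chlorination. The C4a=C5 double bond of 10 is then cut. Condensing a carbanion with an O-alkylated pyrylium salt of the pyranone was considered and put aside, because such a cation has a free C1–H that is attacked in preference to the donor-substituted C4a and an acidic C3 methylene that quenches basic nucleophiles. Instead the pyranone oxygen is exchanged for sulfur (thione 5), the arm is hung on that sulfur by alkylation with bromo ketone 8 (salt 9), and the carbon is delivered intramolecularly to C4a with extrusion of sulfur. The tether decides the regiochemistry.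

**5 to 1.** Thione 5 comes from phosphonate 4, which comes from triflate 3, chloride 2 and kojic acid 1. Kojic acid 1 supplies O2, C1, C3, C4, C4a and C8a with an oxygen on C8a (the handle for C8) and a hydroxymethyl group on C3 (the handle for the chain).

**8 to 6.** Bromo ketone 8 is the monoketal 6 brominated at its only enolisable carbon through silyl enol ether 7.

**18 to 12.** The trisubstituted E alkene of 18 is cut to the α-methyl aldehyde 16 and the stabilised ylide 17. Aldehyde 16 comes from thioester 15 and acid 14, so no γ-hydroxy ester that could lactonise is ever formed. Acid 14 is the regioselective half-ester of anhydride 13, made from (S)-methylsuccinic acid 12. The carboxyl next to the stereocentre of 12 becomes the alkene carbon and the remote one becomes the acid of 24.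

## Alternatives that were turned down

**Alternative 1:** C5 is excised as a one-carbon unit by cutting C4a–C5 and C5–C6, which contracts the carbocycle to a five-membered ketone. In the forward sense a dihalocarbene adds to the silyl enol ether of that ketone and the halocyclopropane opens with loss of halide and silyl to the ring-expanded chloro-enone A1.
- For it: chlorine and enone arrive in one operation with no regiochemical question. The C7/C8 trans-diol is laid down early on a small ring by substrate control. On the certainty of the diol configuration and of the chlorine position this plan is stronger than the chosen one.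
- Against it: A1 still has no pyran. Its propargyl and vinyl groups must be hydrated, cleaved and cyclised, and the ring must be dehydrogenated to the push–pull triene. The C8a stereocentre is made only to be destroyed, the carbene can also attack the vinyl group, and two bulky silyl ethers must be removed near the end, one from the ionisable C8 position. The sequence is long and linear, with the chain attached last through the alkyne.
- Comparison: the chosen route starts from a pyran at the right oxidation level, needs no protecting group on either hydroxyl and forms one C–C bond in the ring-closing step. It pays with a catalyst-controlled quaternary carbinol.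

**Alternative 2:** The pyran is cut at C3–C4 and C1–O2, leaving a carbocycle with a C4 methyl group and an aminomethylene on C8a. In the forward sense the vinylogous enolate at the C4 methyl is C-acylated by the side-chain acyl donor and the new enol oxygen displaces the amine at C1, giving A2.
- For it: it joins the chain and closes the pyran in one flask at a late stage and needs no separate olefination. On convergence it is at least as strong as the chosen route, and the ring stereocentres come from the chiral pool without a chiral catalyst.
- Against it: remodelling a terpene-derived ring to carry the C7 tertiary alcohol, the C8 carbinol and the C5 chlorine is long. The dienolate can be acylated on oxygen or at the wrong carbon. A strong base sits next to an acyl donor with an epimerisable allylic stereocentre and next to a chloro-enone. A2 must lose two silyl ethers, one tertiary and hindered and one on the acid-labile C8.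
- Comparison: the chosen route offers a short, protecting-group-free end game and builds the carbocycle from an achiral ketone. It is less convergent at the pyran.

**Alternative 3:** The C8–C8a bond is cut. In the forward sense a stoichiometric divalent chromium salt with a nickel co-catalyst adds the C8a alkenyl triflate of a pyranylidene to a C8 aldehyde at the end of an arm that already carries C7 as a silyl ether, giving A3.
- For it: it uses the same kind of pyranyl triflate as 19. The C8 carbinol appears directly at the final oxidation level, so no reduction step is needed, and C7 is bought with the arm and not set by an enantioselective catalyst on an advanced intermediate. On these points it is equal or stronger.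
- Against it: the arm must be made enantiopure with a quaternary α-silyloxy aldehyde. The C8 configuration depends on substrate control between methyl and silyloxy on a nearly flat ring. Low-valent chromium threatens the chloro-enone, the aldehyde is neopentyl-like and slow, a full equivalent of a toxic metal is consumed, and A3 still needs deprotection.
- Comparison: the chosen route is catalytic in the ring-closing step, takes C7 from the catalyst and C8 from C7, and uses an arm made in one step from a commercial ketone.

Key step: step 16

Remark on geometry: the exocyclic C4a=C5 bond of 10, 11, 19, 20 and 21 is a push–pull double bond whose geometric isomers are expected to interconvert; each is written as the isomer with the acyl arm on the C8a side.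

Remark on the catalyst: whichever antipode of cis-2-(pentafluorophenyl)-5a,10b-dihydro-4H,6H-indeno[2,1-b][1,2,4]triazolo[4,3-d][1,4]oxazin-2-ium tetrafluoroborate favours the (7S) ketol is used.

## Route

Step 1
Reactants: 1 kojic acid (5-hydroxy-2-(hydroxymethyl)-4H-pyran-4-one)
Product: 2 2-(chloromethyl)-5-hydroxy-4H-pyran-4-one (chlorokojic acid)
Conditions: SOCl2, 23 °C
Reagents that add atoms: thionyl chloride, O=S(Cl)Cl
Why: Chlorodehydroxylation of the activated primary alcohol; the enolic C8a hydroxyl does not react and the product should crystallise from the reaction mixture.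

Step 2
Reactants: 2 2-(chloromethyl)-5-hydroxy-4H-pyran-4-one
Product: 3 6-(chloromethyl)-4-oxo-4H-pyran-3-yl trifluoromethanesulfonate
Conditions: Tf2O, 2,6-lutidine, CH2Cl2, −40 → 0 °C
Reagents that add atoms: trifluoromethanesulfonic anhydride, O=S(=O)(OS(=O)(=O)C(F)(F)F)C(F)(F)F
Why: O-Sulfonylation of the acidic enol gives the alkenyl triflate that later becomes C8; the hindered base does not quaternise at the chloromethyl group.

Step 3
Reactants: 3 6-(chloromethyl)-4-oxo-4H-pyran-3-yl trifluoromethanesulfonate
Product: 4 diethyl {[4-oxo-5-(trifluoromethanesulfonyloxy)-4H-pyran-2-yl]methyl}phosphonate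
Conditions: P(OEt)3, toluene, 100 °C
Reagents that add atoms: triethyl phosphite, CCOP(OCC)OCC
Why: Michaelis–Arbuzov reaction at the activated chloride; an alkenyl triflate does not react with a phosphite without a metal catalyst.

Step 4
Reactants: 4 diethyl {[4-oxo-5-(trifluoromethanesulfonyloxy)-4H-pyran-2-yl]methyl}phosphonate
Product: 5 diethyl {[4-thioxo-5-(trifluoromethanesulfonyloxy)-4H-pyran-2-yl]methyl}phosphonate
Conditions: Lawesson's reagent (0.6 equiv), toluene, 70 °C
Reagents that add atoms: Lawesson's reagent, COc1ccc(cc1)P1(=S)SP(=S)(S1)c1ccc(OC)cc1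
Why: Thionation of the strongly polarised pyranone carbonyl, which exchanges oxygen for sulfur much faster than a phosphonate P=O or a sulfonate.

Step 5
Reactants: 6 3,3-dimethoxybutan-2-one
Product: 8 1-bromo-3,3-dimethoxybutan-2-one, via trimethylsilyl enol ether 7 (not isolated)
Conditions: LiN(iPr)2, Me3SiCl, THF, −78 °C; then NBS, THF, 0 °C
Reagents that add atoms: N-bromosuccinimide, BrN1C(=O)CCC1=O; chlorotrimethylsilane, C[Si](C)(C)Cl (its silyl group is present only in 7)
Why: The methyl group is the only enolisable position, so enol silylation is regiospecific, and bromination of the silyl enol ether under non-acidic conditions keeps the ketal.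

Step 6
Reactants: 5 diethyl {[4-thioxo-5-(trifluoromethanesulfonyloxy)-4H-pyran-2-yl]methyl}phosphonate; 8 1-bromo-3,3-dimethoxybutan-2-one
Product: 10 diethyl {[4-(3,3-dimethoxy-2-oxobutylidene)-5-(trifluoromethanesulfonyloxy)-4H-pyran-2-yl]methyl}phosphonate, via 4-(acylmethylsulfanyl)pyrylium bromide 9 (not isolated)
Conditions: MeCN, 23 °C; then PPh3, i-Pr2NEt, 0 → 23 °C
Reagents that add atoms: none
Why: Eschenmoser-type sulfide contraction: S-alkylation gives 9, the S–CH–CO carbanion closes onto C4a (the only ring carbon within reach, so C1 cannot compete) to a thiirane, and the phosphine removes sulfur to leave the C4a=C5 bond.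

Step 7
Reactants: 10 diethyl {[4-(3,3-dimethoxy-2-oxobutylidene)-5-(trifluoromethanesulfonyloxy)-4H-pyran-2-yl]methyl}phosphonate
Product: 11 diethyl {[4-(1-chloro-3,3-dimethoxy-2-oxobutylidene)-5-(trifluoromethanesulfonyloxy)-4H-pyran-2-yl]methyl}phosphonate
Conditions: NCS, CH2Cl2, 0 °C
Reagents that add atoms: N-chlorosuccinimide, ClN1C(=O)CCC1=O
Why: Electrophilic α-chlorination of a push–pull (doubly vinylogous ester) system at C5, the carbon at which donation from the ring oxygen and enol character of the C6 ketone coincide; the same position is the one halogenated in bicyclic azaphilone chromophores.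

Step 8
Reactants: 12 (S)-methylsuccinic acid
Product: 13 (S)-methylsuccinic anhydride ((3S)-3-methyloxolane-2,5-dione)
Conditions: AcCl, reflux
Reagents that add atoms: none
Why: Cyclodehydration of a 1,4-diacid to the five-membered anhydride; the stereocentre is not touched.

Step 9
Reactants: 13 (S)-methylsuccinic anhydride
Product: 14 (2S)-2-methyl-4-oxo-4-[2-(trimethylsilyl)ethoxy]butanoic acid
Conditions: Me3SiCH2CH2OH, i-Pr2NEt, DMAP (5 mol %), CH2Cl2, −20 → 23 °C
Reagents that add atoms: 2-(trimethylsilyl)ethanol, C[Si](C)(C)CCO
Why: Alcoholysis of the unsymmetrical anhydride should take place mainly at the carbonyl remote from the methyl-bearing carbon (acyl substitution under steric control), leaving the free acid next to the stereocentre; the minor regioisomer is removed here or after step 10.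

Step 10
Reactants: 14 (2S)-2-methyl-4-oxo-4-[2-(trimethylsilyl)ethoxy]butanoic acid
Product: 15 2-(trimethylsilyl)ethyl (3S)-4-(ethylsulfanyl)-3-methyl-4-oxobutanoate
Conditions: EtSH, EDC·HCl, DMAP (10 mol %), CH2Cl2, 0 °C
Reagents that add atoms: ethanethiol, CCS
Why: Steglich-type thioesterification; carbodiimide activation at 0 °C with a thiol nucleophile should not epimerise the α-methyl centre.

Step 11
Reactants: 15 2-(trimethylsilyl)ethyl (3S)-4-(ethylsulfanyl)-3-methyl-4-oxobutanoate
Product: 16 2-(trimethylsilyl)ethyl (3S)-3-methyl-4-oxobutanoate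
Conditions: Et3SiH, Pd/C (10 wt % palladium on carbon, 5 mol %), acetone, 23 °C
Reagents that add atoms: none
Why: Fukuyama reduction takes the thioester to the aldehyde under neutral conditions, so the α-stereocentre is kept, the ester is untouched and no γ-hydroxy ester that could lactonise is formed; 16 is used at once.

Step 12
Reactants: 16 2-(trimethylsilyl)ethyl (3S)-3-methyl-4-oxobutanoate; 17 2-(triphenyl-λ5-phosphanylidene)propanal
Product: 18 2-(trimethylsilyl)ethyl (3S,4E)-3,5-dimethyl-6-oxohex-4-enoate
Conditions: toluene, 80 °C
Reagents that add atoms: none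
Why: Wittig reaction of a stabilised formyl ylide, which gives the trisubstituted E enal under thermodynamic control and is mild enough for an α-branched aldehyde; the less electrophilic product enal should not react further.

Step 13
Reactants: 11 diethyl {[4-(1-chloro-3,3-dimethoxy-2-oxobutylidene)-5-(trifluoromethanesulfonyloxy)-4H-pyran-2-yl]methyl}phosphonate; 18 2-(trimethylsilyl)ethyl (3S,4E)-3,5-dimethyl-6-oxohex-4-enoate
Product: 19 2-(trimethylsilyl)ethyl (3S,4E,6E)-7-[4-(1-chloro-3,3-dimethoxy-2-oxobutylidene)-5-(trifluoromethanesulfonyloxy)-4H-pyran-2-yl]-3,5-dimethylhepta-4,6-dienoate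
Conditions: LiN(SiMe3)2, THF, −78 °C; then 18, −78 → 0 °C
Reagents that add atoms: none
Why: Vinylogous Horner–Wadsworth–Emmons olefination: the C3 methylene is the only acidic site of 11, its anion is stabilised through the pyranylidene ketone and reacts at the carbon next to phosphorus, and the stabilised reagent should give the E alkene; a preformed anion with no excess base protects the allylic stereocentre of 18.

Step 14
Reactants: 19 2-(trimethylsilyl)ethyl (3S,4E,6E)-7-[4-(1-chloro-3,3-dimethoxy-2-oxobutylidene)-5-(trifluoromethanesulfonyloxy)-4H-pyran-2-yl]-3,5-dimethylhepta-4,6-dienoate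
Product: 20 2-(trimethylsilyl)ethyl (3S,4E,6E)-7-[4-(1-chloro-3,3-dimethoxy-2-oxobutylidene)-5-formyl-4H-pyran-2-yl]-3,5-dimethylhepta-4,6-dienoate
Conditions: Pd(PPh3)4 (5 mol %), CO (1 atm), Bu3SnH (slow addition), LiCl, THF, 50 °C
Reagents that add atoms: carbon monoxide, [C-]#[O+]
Why: Palladium-catalysed reductive carbonylation (formylation) of an alkenyl triflate: zerovalent palladium inserts into the C8a–O bond much faster than into the C5–Cl bond, CO inserts, and slow delivery of the tin hydride lets the acylpalladium, not the alkenylpalladium, take the hydride.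

Step 15
Reactants: 20 2-(trimethylsilyl)ethyl (3S,4E,6E)-7-[4-(1-chloro-3,3-dimethoxy-2-oxobutylidene)-5-formyl-4H-pyran-2-yl]-3,5-dimethylhepta-4,6-dienoate
Product: 21 2-(trimethylsilyl)ethyl (3S,4E,6E)-7-[4-(1-chloro-2,3-dioxobutylidene)-5-formyl-4H-pyran-2-yl]-3,5-dimethylhepta-4,6-dienoate
Conditions: PPTS (20 mol %), acetone/H2O (10:1), 40 °C
Reagents that add atoms: water, O
Why: Acid-catalysed ketal hydrolysis; the neighbouring C6 carbonyl is a doubly vinylogous ester and retards oxocarbenium formation little, so a mild acid that spares the silylethyl ester should suffice; 21 is dried azeotropically and used crude.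

Step 16
Reactants: 21 2-(trimethylsilyl)ethyl (3S,4E,6E)-7-[4-(1-chloro-2,3-dioxobutylidene)-5-formyl-4H-pyran-2-yl]-3,5-dimethylhepta-4,6-dienoate
Product: 22 2-(trimethylsilyl)ethyl (3S,4E,6E)-7-[(7S)-5-chloro-7-hydroxy-7-methyl-6,8-dioxo-7,8-dihydro-6H-isochromen-3-yl]-3,5-dimethylhepta-4,6-dienoate
Conditions: N-C6F5 cis-aminoindanol triazolium BF4 salt (10 mol %, the enantiomer that delivers 22), Et3N (10 mol %), toluene, 4 Å molecular sieves, 23 °C
Reagents that add atoms: none
Why: The carbene freed from the triazolium salt adds to the C8 aldehyde and proton transfer gives the hydroxy-enamine (Breslow intermediate), in which C8 is an acyl-anion equivalent. C8 attacks the C7 ketone in a 6-exo-trig closure that forms the carbocycle (C4a, C5, C6, C7, C8, C8a), and collapse of the adduct releases the carbene and leaves the C8 ketone. The closest known reaction is the enantioselective intramolecular aldehyde–ketone crossed benzoin catalysed by chiral bicyclic triazolium carbenes, which gives six-membered ketols with a tertiary carbinol. C7 is set by the catalyst: the indane-fused backbone blocks one face of the enaminol, and a hydrogen bond from its hydroxyl to the ketone oxygen fixes which face of the C7 carbonyl is presented; the chain stereocentre is too remote to interfere. Only the aldehyde has the C–H needed to become the donor, and the C7 ketone is the acceptor because it is activated by the adjacent C6 carbonyl and carries only a methyl group. Attack at C6 would need a five-membered ring and a deactivated cross-conjugated carbonyl. The electron-poor N-aryl group and the weak base favour acyl-anion over homoenolate behaviour of this enal-type aldehyde (whose β-carbon C1 carries the ring oxygen) and keep the methyl ketone from enolising. Rotation about the push–pull C4a=C5 bond feeds both geometric isomers of 21 through the one that can cyclise.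

Step 17
Reactants: 22 2-(trimethylsilyl)ethyl (3S,4E,6E)-7-[(7S)-5-chloro-7-hydroxy-7-methyl-6,8-dioxo-7,8-dihydro-6H-isochromen-3-yl]-3,5-dimethylhepta-4,6-dienoate
Product: 23 2-(trimethylsilyl)ethyl (3S,4E,6E)-7-[(7S,8R)-5-chloro-7,8-dihydroxy-7-methyl-6-oxo-7,8-dihydro-6H-isochromen-3-yl]-3,5-dimethylhepta-4,6-dienoate
Conditions: NaBH(OAc)3, MeCN/AcOH (10:1), −20 °C; NaHCO3 quench
Reagents that add atoms: none
Why: Hydroxyl-directed reduction: the C7 hydroxyl exchanges onto boron and delivers hydride intramolecularly to the face of C8 on which it sits, so the new C8 hydroxyl ends up trans to it (8R). The reagent hardly reduces ketones it is not bound to, and C8 (a singly vinylogous ester carbonyl) should be more electrophilic than C6 (pyranone-like, doubly vinylogous).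

Step 18
Reactants: 23 2-(trimethylsilyl)ethyl (3S,4E,6E)-7-[(7S,8R)-5-chloro-7,8-dihydroxy-7-methyl-6-oxo-7,8-dihydro-6H-isochromen-3-yl]-3,5-dimethylhepta-4,6-dienoate
Product: 24 (3S,4E,6E)-7-[(7S,8R)-5-chloro-7,8-dihydroxy-7-methyl-6-oxo-7,8-dihydro-6H-isochromen-3-yl]-3,5-dimethylhepta-4,6-dienoic acid (target)
Conditions: Bu4NF, AcOH (1:1), THF, 0 → 23 °C
Reagents that add atoms: none
Why: Fluoride attacks silicon and the 2-silylethyl ester fragments by β-elimination to the carboxylate, fluorosilane and ethene; buffering with acetic acid keeps the medium near neutral for the ketol and the C8 carbinol.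

## Compound list

1 | kojic acid (5-hydroxy-2-(hydroxymethyl)-4H-pyran-4-one) | OCC1=CC(=O)C(O)=CO1 | starting material
2 | 2-(chloromethyl)-5-hydroxy-4H-pyran-4-one | ClCC1=CC(=O)C(O)=CO1 | intermediate
3 | 6-(chloromethyl)-4-oxo-4H-pyran-3-yl trifluoromethanesulfonate | ClCC1=CC(=O)C(OS(=O)(=O)C(F)(F)F)=CO1 | intermediate
4 | diethyl {[4-oxo-5-(trifluoromethanesulfonyloxy)-4H-pyran-2-yl]methyl}phosphonate | CCOP(=O)(OCC)CC1=CC(=O)C(OS(=O)(=O)C(F)(F)F)=CO1 | intermediate
5 | diethyl {[4-thioxo-5-(trifluoromethanesulfonyloxy)-4H-pyran-2-yl]methyl}phosphonate | CCOP(=O)(OCC)CC1=CC(=S)C(OS(=O)(=O)C(F)(F)F)=CO1 | intermediate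
6 | 3,3-dimethoxybutan-2-one | CC(=O)C(C)(OC)OC | starting material
7 | [(3,3-dimethoxybut-1-en-2-yl)oxy]trimethylsilane | C=C(O[Si](C)(C)C)C(C)(OC)OC | intermediate (not isolated)
8 | 1-bromo-3,3-dimethoxybutan-2-one | BrCC(=O)C(C)(OC)OC | intermediate
9 | 2-[(diethoxyphosphoryl)methyl]-4-[(3,3-dimethoxy-2-oxobutyl)sulfanyl]-5-(trifluoromethanesulfonyloxy)pyrylium bromide | CCOP(=O)(OCC)Cc1cc(SCC(=O)C(C)(OC)OC)c(OS(=O)(=O)C(F)(F)F)c[o+]1.[Br-] | intermediate (not isolated)
10 | diethyl {[4-(3,3-dimethoxy-2-oxobutylidene)-5-(trifluoromethanesulfonyloxy)-4H-pyran-2-yl]methyl}phosphonate | CCOP(=O)(OCC)CC1=C/C(=C/C(=O)C(C)(OC)OC)C(OS(=O)(=O)C(F)(F)F)=CO1 | intermediate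
11 | diethyl {[4-(1-chloro-3,3-dimethoxy-2-oxobutylidene)-5-(trifluoromethanesulfonyloxy)-4H-pyran-2-yl]methyl}phosphonate | CCOP(=O)(OCC)CC1=C/C(=C(\Cl)C(=O)C(C)(OC)OC)C(OS(=O)(=O)C(F)(F)F)=CO1 | intermediate
12 | (S)-methylsuccinic acid ((2S)-2-methylbutanedioic acid) | OC(=O)[C@@H](C)CC(=O)O | starting material
13 | (S)-methylsuccinic anhydride ((3S)-3-methyloxolane-2,5-dione) | O=C1[C@@H](C)CC(=O)O1 | intermediate
14 | (2S)-2-methyl-4-oxo-4-[2-(trimethylsilyl)ethoxy]butanoic acid | OC(=O)[C@@H](C)CC(=O)OCC[Si](C)(C)C | intermediate
15 | 2-(trimethylsilyl)ethyl (3S)-4-(ethylsulfanyl)-3-methyl-4-oxobutanoate | CCSC(=O)[C@@H](C)CC(=O)OCC[Si](C)(C)C | intermediate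
16 | 2-(trimethylsilyl)ethyl (3S)-3-methyl-4-oxobutanoate | O=C[C@@H](C)CC(=O)OCC[Si](C)(C)C | intermediate
17 | 2-(triphenyl-λ5-phosphanylidene)propanal | CC(C=O)=P(c1ccccc1)(c1ccccc1)c1ccccc1 | starting material
18 | 2-(trimethylsilyl)ethyl (3S,4E)-3,5-dimethyl-6-oxohex-4-enoate | O=C/C(C)=C/[C@@H](C)CC(=O)OCC[Si](C)(C)C | intermediate
19 | 2-(trimethylsilyl)ethyl (3S,4E,6E)-7-[4-(1-chloro-3,3-dimethoxy-2-oxobutylidene)-5-(trifluoromethanesulfonyloxy)-4H-pyran-2-yl]-3,5-dimethylhepta-4,6-dienoate | CC(/C=C/C1=C/C(=C(\Cl)C(=O)C(C)(OC)OC)C(OS(=O)(=O)C(F)(F)F)=CO1)=C\[C@@H](C)CC(=O)OCC[Si](C)(C)C | intermediate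
20 | 2-(trimethylsilyl)ethyl (3S,4E,6E)-7-[4-(1-chloro-3,3-dimethoxy-2-oxobutylidene)-5-formyl-4H-pyran-2-yl]-3,5-dimethylhepta-4,6-dienoate | CC(/C=C/C1=C/C(=C(\Cl)C(=O)C(C)(OC)OC)C(C=O)=CO1)=C\[C@@H](C)CC(=O)OCC[Si](C)(C)C | intermediate
21 | 2-(trimethylsilyl)ethyl (3S,4E,6E)-7-[4-(1-chloro-2,3-dioxobutylidene)-5-formyl-4H-pyran-2-yl]-3,5-dimethylhepta-4,6-dienoate | CC(/C=C/C1=C/C(=C(\Cl)C(=O)C(C)=O)C(C=O)=CO1)=C\[C@@H](C)CC(=O)OCC[Si](C)(C)C | intermediate (precursor of the key step)
22 | 2-(trimethylsilyl)ethyl (3S,4E,6E)-7-[(7S)-5-chloro-7-hydroxy-7-methyl-6,8-dioxo-7,8-dihydro-6H-isochromen-3-yl]-3,5-dimethylhepta-4,6-dienoate | CC(/C=C/C1=CC2=C(Cl)C(=O)[C@@](C)(O)C(=O)C2=CO1)=C\[C@@H](C)CC(=O)OCC[Si](C)(C)C | intermediate (product of the key step)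
23 | 2-(trimethylsilyl)ethyl (3S,4E,6E)-7-[(7S,8R)-5-chloro-7,8-dihydroxy-7-methyl-6-oxo-7,8-dihydro-6H-isochromen-3-yl]-3,5-dimethylhepta-4,6-dienoate | CC(/C=C/C1=CC2=C(Cl)C(=O)[C@@](C)(O)[C@H](O)C2=CO1)=C\[C@@H](C)CC(=O)OCC[Si](C)(C)C | intermediate
24 | (3S,4E,6E)-7-[(7S,8R)-5-chloro-7,8-dihydroxy-7-methyl-6-oxo-7,8-dihydro-6H-isochromen-3-yl]-3,5-dimethylhepta-4,6-dienoic acid | CC(/C=C/C1=CC2=C(Cl)C(=O)[C@@](C)(O)[C@H](O)C2=CO1)=C\[C@@H](C)CC(=O)O | target

## Step count and least certain steps

Total: 18 steps. Longest linear sequence: 12 steps from kojic acid 1 (steps 1–4, 6, 7, 13–18). The chain fragment takes 5 steps (8–12) and the arm 1 step (5).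

**Step 16 (key step).**
- What may go wrong: the extended enaminol may be protonated at C1 (homoenolate channel), which stalls turnover. The C7 methyl ketone may enolise and attack the aldehyde in an aldol reaction. Facial discrimination may be poor, because the ketone is flanked by a methyl group and a flat acyl carbon of similar size.
- Fallback: reverse the polarity of the C7–C8 closure and add the C7 oxygen afterwards. It sets out from thione 5 and enal 18 and returns at 22. Thione 5 is alkylated with commercial 1-bromobutan-2-one to 2-[(diethoxyphosphoryl)methyl]-4-[(2-oxobutyl)sulfanyl]-5-(trifluoromethanesulfonyloxy)pyrylium bromide F1, which is contracted as in step 6 (PPh3, i-Pr2NEt) to diethyl {[4-(2-oxobutylidene)-5-(trifluoromethanesulfonyloxy)-4H-pyran-2-yl]methyl}phosphonate F2. Chlorination as in step 7 gives diethyl {[4-(1-chloro-2-oxobutylidene)-5-(trifluoromethanesulfonyloxy)-4H-pyran-2-yl]methyl}phosphonate F3, and olefination with 18 as in step 13 gives 2-(trimethylsilyl)ethyl (3S,4E,6E)-7-[4-(1-chloro-2-oxobutylidene)-5-(trifluoromethanesulfonyloxy)-4H-pyran-2-yl]-3,5-dimethylhepta-4,6-dienoate F4. Methoxycarbonylation of the triflate (Pd(OAc)2, 1,3-bis(diphenylphosphino)propane, CO, MeOH, Et3N, DMF, 60 °C) gives 2-(trimethylsilyl)ethyl (3S,4E,6E)-7-[4-(1-chloro-2-oxobutylidene)-5-(methoxycarbonyl)-4H-pyran-2-yl]-3,5-dimethylhepta-4,6-dienoate F5. LiN(SiMe3)2 in THF at −78 °C then closes the ring by Dieckmann-type acylation of the C7 enolate by the C8 ester to 2-(trimethylsilyl)ethyl (3S,4E,6E)-7-(5-chloro-8-hydroxy-7-methyl-6-oxo-6H-isochromen-3-yl)-3,5-dimethylhepta-4,6-dienoate F6. Hydroxylation of its sodium enolate at C7 with an enantiopure camphor-derived N-sulfonyloxaziridine (reagent control), or with 2-iodoxybenzoic acid if the reagent shows no preference, leads to 22. If C7 control is poor, the two C7 epimers are diastereomers and would be separated by chromatography.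

**Step 6.**
- What may go wrong: loss of the acidic C3 methylene proton can park salt 9 as its anhydrobase and slow ring closure to the thiirane, and the amine or the phosphine can add at C1 of the cationic ring.
- Fallback: form the same bond without a cationic intermediate or a base. It sets out from 8 and 5 and returns at 10. Bromide 8 is converted with N,N'-ditosylhydrazine and DBU into 1-diazo-3,3-dimethoxybutan-2-one F7. Rh2(OAc)4 (1 mol %) in CH2Cl2 transfers its acyl carbene to the sulfur of 5, and the thiocarbonyl ylide closes to the spiro thiirane diethyl {[2-(2,2-dimethoxypropanoyl)-4-(trifluoromethanesulfonyloxy)-6-oxa-1-thiaspiro[2.5]octa-4,7-dien-7-yl]methyl}phosphonate F8. PPh3 desulfurises F8 in the same flask to 10.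

**Step 14.**
- What may go wrong: the alkenylpalladium species may capture hydride before CO inserts (hydrodetriflation), or the tin hydride may reduce the chloro-enone by conjugate reduction or dechlorination.
- Fallback: bring in C8 as an alcohol with no hydride donor present. It sets out from 19 and returns at 20. Stille coupling of 19 with (tributylstannyl)methanol (Pd(PPh3)4, LiCl, 1,4-dioxane, 90 °C) gives 2-(trimethylsilyl)ethyl (3S,4E,6E)-7-[4-(1-chloro-3,3-dimethoxy-2-oxobutylidene)-5-(hydroxymethyl)-4H-pyran-2-yl]-3,5-dimethylhepta-4,6-dienoate F9. MnO2 in CH2Cl2 oxidises the allylic alcohol to 20.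

**Step 17.**
- What may go wrong: the C7 hydroxyl is flanked by two ketones, so hydride may also be delivered to C6, and the acidic medium may ionise the new C8 carbinol, with loss of configuration or elimination.
- Fallback: replace substrate direction by catalyst control at neutral pH. It sets out from 22 and returns at 23. A panel of ketoreductases (NADPH recycled with glucose and glucose dehydrogenase, phosphate buffer pH 7 with DMSO co-solvent) is screened for an enzyme that reduces only the C8 ketone to the (8R) alcohol. No new compound is made on the way.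

## Further compounds

F1 | step 16 | 2-[(diethoxyphosphoryl)methyl]-4-[(2-oxobutyl)sulfanyl]-5-(trifluoromethanesulfonyloxy)pyrylium bromide | CCOP(=O)(OCC)Cc1cc(SCC(=O)CC)c(OS(=O)(=O)C(F)(F)F)c[o+]1.[Br-]
F2 | step 16 | diethyl {[4-(2-oxobutylidene)-5-(trifluoromethanesulfonyloxy)-4H-pyran-2-yl]methyl}phosphonate | CCOP(=O)(OCC)CC1=C/C(=C/C(=O)CC)C(OS(=O)(=O)C(F)(F)F)=CO1
F3 | step 16 | diethyl {[4-(1-chloro-2-oxobutylidene)-5-(trifluoromethanesulfonyloxy)-4H-pyran-2-yl]methyl}phosphonate | CCOP(=O)(OCC)CC1=C/C(=C(\Cl)C(=O)CC)C(OS(=O)(=O)C(F)(F)F)=CO1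
F4 | step 16 | 2-(trimethylsilyl)ethyl (3S,4E,6E)-7-[4-(1-chloro-2-oxobutylidene)-5-(trifluoromethanesulfonyloxy)-4H-pyran-2-yl]-3,5-dimethylhepta-4,6-dienoate | CC(/C=C/C1=C/C(=C(\Cl)C(=O)CC)C(OS(=O)(=O)C(F)(F)F)=CO1)=C\[C@@H](C)CC(=O)OCC[Si](C)(C)C
F5 | step 16 | 2-(trimethylsilyl)ethyl (3S,4E,6E)-7-[4-(1-chloro-2-oxobutylidene)-5-(methoxycarbonyl)-4H-pyran-2-yl]-3,5-dimethylhepta-4,6-dienoate | CC(/C=C/C1=C/C(=C(\Cl)C(=O)CC)C(C(=O)OC)=CO1)=C\[C@@H](C)CC(=O)OCC[Si](C)(C)C
F6 | step 16 | 2-(trimethylsilyl)ethyl (3S,4E,6E)-7-(5-chloro-8-hydroxy-7-methyl-6-oxo-6H-isochromen-3-yl)-3,5-dimethylhepta-4,6-dienoate | CC(/C=C/C1=CC2=C(Cl)C(=O)C(C)=C(O)C2=CO1)=C\[C@@H](C)CC(=O)OCC[Si](C)(C)C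
F7 | step 6 | 1-diazo-3,3-dimethoxybutan-2-one | [N-]=[N+]=CC(=O)C(C)(OC)OC
F8 | step 6 | diethyl {[2-(2,2-dimethoxypropanoyl)-4-(trifluoromethanesulfonyloxy)-6-oxa-1-thiaspiro[2.5]octa-4,7-dien-7-yl]methyl}phosphonate (racemic, transient) | CCOP(=O)(OCC)CC1=CC2(SC2C(=O)C(C)(OC)OC)C(OS(=O)(=O)C(F)(F)F)=CO1
F9 | step 14 | 2-(trimethylsilyl)ethyl (3S,4E,6E)-7-[4-(1-chloro-3,3-dimethoxy-2-oxobutylidene)-5-(hydroxymethyl)-4H-pyran-2-yl]-3,5-dimethylhepta-4,6-dienoate | CC(/C=C/C1=C/C(=C(\Cl)C(=O)C(C)(OC)OC)C(CO)=CO1)=C\[C@@H](C)CC(=O)OCC[Si](C)(C)C
F0 | step 17 | none | none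
A1 | alternative 1 | 2-chloro-4-ethenyl-5,6-bis[(tert-butyldimethylsilyl)oxy]-6-methyl-3-(prop-2-yn-1-yl)cyclohex-2-en-1-one (configuration as in the SMILES) | C#CCC1=C(Cl)C(=O)[C@@](C)(O[Si](C)(C)C(C)(C)C)[C@H](O[Si](C)(C)C(C)(C)C)[C@H]1C=C
A2 | alternative 2 | 7,8-bis(tert-butyldimethylsilyl) ether of the 2-(trimethylsilyl)ethyl ester of the target | CC(/C=C/C1=CC2=C(Cl)C(=O)[C@@](C)(O[Si](C)(C)C(C)(C)C)[C@H](O[Si](C)(C)C(C)(C)C)C2=CO1)=C\[C@@H](C)CC(=O)OCC[Si](C)(C)C
A3 | alternative 3 | C7 triethylsilyl ether of the 2-(trimethylsilyl)ethyl ester of the target | CC(/C=C/C1=CC2=C(Cl)C(=O)[C@@](C)(O[Si](CC)(CC)CC)[C@H](O)C2=CO1)=C\[C@@H](C)CC(=O)OCC[Si](C)(C)C
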